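Slowness is what this flask shows soonest. In the epsilon run, which is the flask asked about, followed so far, the target grows at 0.152 h⁻¹, counted as a share of the charge, over the first interval and at 0.0400 h⁻¹ over the second, so the rate is lower by a factor of 3.81.

all flasks: starting material 20 mM

| charge | partner | protic impurity | temperature | remark | time |
|---|---|---|---|---|---|
| epsilon | 40 mM | 20 mM | 100 °C | the very flask that is asked about, followed so far |  |
| delta | 40 mM | 20 mM | 85 °C | run made earlier |  |
| flask | 40.0 mM | 20.0 mM | 100 °C |  | 15 h |

| run | time / h | target / % |
|---|---|---|
| epsilon | 2.00 | 30.5 |
| epsilon | 4.00 | 38.5 |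
| epsilon | 6.00 | 42.2 |
| epsilon | 8.00 | 43.6 |
| epsilon | 10.0 | 44.2 |
| epsilon | 12.0 | 44.2 |
| delta | 4.00 | 25.1 |
| delta | 8.00 | 34.2 |
| delta | 12.0 | 38.6 |
| delta | 15.0 | 41.3 |
| delta | 20.0 | 42.3 |
| delta | 25.0 | 43.6 |

(standard deviation of a reading: 0.5 percentage points)

- removed target is counted in
- additions bring no volume worth counting

- violet: at 15 h take out 90 % of the target then present, then wait 5.0 h
- red: change nothing and wait 5.0 h more
- blue: at 15 h raise the temperature by 10 K, then wait 5.0 h
- amber: at 15 h add partner, 50.0 % of the amount charged, then wait 5.0 h

- target, in percent of the starting material first charged, at 15 h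
- the remedy with the largest gain of target, or "none" below 2 percentage points (violet / red / blue / amber / none)
- target present, with what was taken out counted in, in percent of the starting material first charged, after red
- target present, with what was taken out counted in, in percent of the starting material first charged, after blue

In the epsilon run the next intervals give 0.0185 h⁻¹ and 0.00700 h⁻¹, further factors of 2.16 and 2.64, and together the rate as read has fallen by a factor of 21.7. The gain from 8.00 h to 10.0 h is 0.6 percentage points, close to the scatter of 0.5 points, so the chain of factors can't be read further. The target readings do not show what slows the rate.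

For the start I take the first rate, whose interval has its middle 0.5 of an interval after the start, and raise it by the square root of the first factor. That gives an estimated start rate of 0.298 h⁻¹. The last reading of 44.2 % over that start rate is 1.48 h; I call this the working time, the hours of unslowed running that the yield is worth. It is shorter than the 12.0 h on the clock.

The delta run, reckoned the same way, starts at 0.104 h⁻¹, lower by a factor of 2.87. Its working time is 4.18 h, longer by a factor of 2.82, which restates that the last readings of the two runs, 43.6 % and 44.2 %, lie close. I would commit to about 44.2 % at 15 h.

The forecast gives 44.3 % now, between 43.6 % and 45 %, then 44.4 % after red, 44.4 % after blue, and as best remedy none: “Waiting, heating, adding partner or removing target then gain nothing.”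

The flask gives 43.2 %, then 41.5 % after red and 39.0 % after blue, and the best remedy is amber, with a gain of 6.8 points.

    starting material + partner ⇌ isomer of the product (K = 2100 M⁻¹, k = 0.0670 M⁻¹ min⁻¹, Ea = 68.0 kJ mol⁻¹, ΔH = 0 kJ mol⁻¹)
    starting material + partner ⇌ target (K = 230 M⁻¹, k = 0.130 M⁻¹ min⁻¹, Ea = 75.0 kJ mol⁻¹, ΔH = −13.0 kJ mol⁻¹)
    partner + protic impurity → quenched reagent (k = 0.290 M⁻¹ min⁻¹, Ea = 63.0 kJ mol⁻¹)
    (constants at 100 °C)

The flask's working time comes to 1.45 h, yet at 15.0 h it still holds 25.1 % of its starting material. The neighbour charged with 5.0 mM of protic impurity keeps the flask's charges of starting material and partner, and the target's step holds no protic impurity, so I give it the same start rate. Its 51.6 % makes a working time of 1.73 h, longer by a factor of 1.19, and at 15.0 h it has 43 % of its partner left, against 15 % in the flask.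

The earlier runs and the new flask were computed with made-up constants; noise was put on by code.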